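## Retrosynthetic overview

- The target is epicatechin gallate-(4β→6)-epicatechin gallate-(4β→8)-epicatechin gallate. The last operations are global O-debenzylation/debromination and, before that, invertive galloylation at C3 of the top (T) and middle (M) units.
- Both interflavan bonds are cut as umpolung α-arylations of a flavan-3-one: C4, normally the nucleophilic enolate carbon, is turned into an enolonium by trivalent iodine and attacked by the nucleophilic ring-A carbon of the next unit.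
- Order of bond formation: C4(T)–C6(M) first, monomer on monomer with C8 blocked by bromine; then C4(M)–C8(B).
- Building blocks: one 8-bromo flavan-3-one from (+)-catechin, used as enolonium precursor and as nucleophile, and per-benzylated (−)-epicatechin gallate as unit B, assembled from (−)-epicatechin and 3,4,5-tris(benzyloxy)benzoic acid.
- No ring is built; the three pyran rings come from the flavan-3-ol pool. C2 controls C4, and C4 controls C3.

Assumption: (+)-catechin, (−)-epicatechin and 3,4,5-tris(benzyloxy)benzoic acid are bought. The route is a paper design and has not been run.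

## Route

Step 1
Reactants: 1 (+)-catechin
Product: 2 5,7,3',4'-tetra-O-benzyl-(+)-catechin
Conditions: BnBr (4.4 equiv), K2CO3 (5 equiv), DMF, −10 °C to rt, 16 h
Reagents that add atoms: benzyl bromide, BrCc1ccccc1
Why: Williamson ether synthesis on the four phenols leaves the secondary 3-OH free and touches no stereocentre.

Step 2
Reactants: 2 5,7,3',4'-tetra-O-benzyl-(+)-catechin
Product: 3 8-bromo-5,7,3',4'-tetra-O-benzyl-(+)-catechin
Conditions: NBS (1.05 equiv), CH2Cl2, −78 °C to rt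
Reagents that add atoms: N-bromosuccinimide, O=C1CCC(=O)N1Br
Why: Electrophilic aromatic bromination goes to C8 of ring A, the more accessible oxygen-flanked position; the bromine later forces attack at C6 and leaves in the final hydrogenolysis.

Step 3
Reactants: 3 8-bromo-5,7,3',4'-tetra-O-benzyl-(+)-catechin
Product: 4 (2R)-8-bromo-5,7,3',4'-tetra-O-benzylflavan-3-one
Conditions: Dess–Martin periodinane (1.5 equiv), wet CH2Cl2, rt
Reagents that add atoms: none
Why: Dess–Martin oxidation of the secondary alcohol under neutral conditions keeps the C2 stereocentre, now α to the ketone, intact.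

Step 4
Reactants: 4 (2R)-8-bromo-5,7,3',4'-tetra-O-benzylflavan-3-one
Product: 5 C3=C4 trimethylsilyl enol ether of 4
Conditions: LiN(SiMe3)2 (1.1 equiv), Me3SiCl (1.5 equiv, present from the start), THF, −78 °C; pentane, filtration
Reagents that add atoms: chlorotrimethylsilane, C[Si](C)(C)Cl
Why: Kinetic enolate formation with internal silyl quench removes a benzylic C4 methylene proton and not the α-alkoxy C2 methine proton, so C2 stays (R).

Step 5
Reactants: 5 C3=C4 trimethylsilyl enol ether of 4; 4 (2R)-8-bromo-5,7,3',4'-tetra-O-benzylflavan-3-one (3 equiv, excess recovered)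
Product: 7 (4β→6)-linked diketone dimer T–M, via O-iodanyl enolonium 6 (not isolated)
Conditions: PhI(OH)OTs (1.2 equiv), BF3·OEt2 (1.5 equiv), CH2Cl2, −78 °C, add 5, 5 min; then 4, −78 to −40 °C; NaHCO3 quench
Reagents that add atoms: none
Why: Proposed new method: umpolung α-arylation of a ketone through a trivalent-iodine enolonium (closest known type: PhI(OH)OTs/BF3 enolonium arylation of silyl enol ethers by electron-rich arenes, a Friedel–Crafts-type attack on the O-bound iodane); C4 of 6 is a benzylic α-keto cation equivalent that is attacked by C6, the only free ring-A position of 4, anti to the 2-aryl group, and because the new C4–H is doubly benzylic and α to the ketone the product settles to the 2,4-trans (4β) epimer with the new aryl pseudo-axial and clear of the 5-benzyloxy group.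

Step 6
Reactants: 7 (4β→6)-linked diketone dimer T–M
Product: 8 mono trimethylsilyl enol ether of 7 at the unit-M ketone
Conditions: LiN(SiMe3)2 (1.05 equiv), Me3SiCl (1.5 equiv, present from the start), THF, −78 °C; pentane, filtration
Reagents that add atoms: chlorotrimethylsilane, C[Si](C)(C)Cl
Why: Kinetic enolate silylation takes the unhindered C4 methylene of unit M, because the C4–H of unit T is a tertiary diarylmethine walled in by four ortho substituents and both C2–H are α-alkoxy methines.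

Step 7
Reactants: 9 (−)-epicatechin
Product: 10 5,7,3',4'-tetra-O-benzyl-(−)-epicatechin
Conditions: BnBr (4.4 equiv), K2CO3 (5 equiv), DMF, −10 °C to rt, 16 h, argon
Reagents that add atoms: benzyl bromide, BrCc1ccccc1
Why: Williamson ether synthesis on the four phenols leaves the secondary 3-OH free; the mild carbonate base at or below room temperature does not epimerise C2, and C3 is not touched.

Step 8
Reactants: 10 5,7,3',4'-tetra-O-benzyl-(−)-epicatechin; 11 3,4,5-tris(benzyloxy)benzoic acid (1.5 equiv)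
Product: 12 hepta-O-benzyl-(−)-epicatechin gallate
Conditions: DCC (1.6 equiv), DMAP (0.3 equiv), CH2Cl2, 0 °C to rt
Reagents that add atoms: none
Why: Steglich esterification acylates the axial 3-OH through the acylpyridinium intermediate; the C3–O bond is not broken, so the (2R,3R) configuration is retained.

Step 9
Reactants: 8 mono trimethylsilyl enol ether of 7; 12 hepta-O-benzyl-(−)-epicatechin gallate (3 equiv, excess recovered)
Product: 14 bis-ketone trimer T–M–B, via O-iodanyl enolonium 13 (not isolated)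
Conditions: PhI(OH)OTs (1.2 equiv), BF3·OEt2 (1.5 equiv), CH2Cl2, −78 °C, add 8, 5 min; then 12, −78 to −40 °C; NaHCO3 quench
Reagents that add atoms: none
Why: Proposed new method: the same trivalent-iodine enolonium α-arylation (closest known type as in step 5); C4 of unit M is attacked by C8 of 12, the position that benzylated flavan-3-ols offer to C4 electrophiles, anti to the 2-aryl group of unit M, and the epimerisable C4 again settles 2,4-trans (4β).

Step 10
Reactants: 14 bis-ketone trimer T–M–B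
Product: 15 3β,3β-diol trimer (units T and M both 2,3-trans-3,4-cis)
Conditions: NaBH4 (4 equiv), CeCl3·7H2O (2.5 equiv), THF/MeOH, −78 to −40 °C
Reagents that add atoms: none
Why: Luche reduction; in each ketone hydride adds axially to the face anti to the pseudo-axial 4β-aryl group (Felkin-type control), giving the 3β-alcohols, and the cold, non-basic conditions avoid C4 epimerisation and spare the gallate ester and the aryl bromides.

Step 11
Reactants: 15 3β,3β-diol trimer; 11 3,4,5-tris(benzyloxy)benzoic acid (5 equiv)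
Product: 16 dibromo henicosa-O-benzyl trigallate trimer (all units 2,3-cis; T and M 3,4-trans)
Conditions: PPh3 (5 equiv), DIAD (5 equiv), toluene, 0 °C to rt
Reagents that add atoms: none
Why: Double Mitsunobu esterification; the carboxylate displaces each equatorial oxyphosphonium group by SN2 from the α face, anti to the 4β-aryl group, so both C3 centres invert to the 3α-gallates of the epicatechin series.

Step 12
Reactants: 16 dibromo henicosa-O-benzyl trigallate trimer
Product: 17 epicatechin gallate-(4β→6)-epicatechin gallate-(4β→8)-epicatechin gallate (CNP0183218.1)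
Conditions: H2 (1 atm), Pd(OH)2/C, NaOAc (2.2 equiv), THF/MeOH/H2O, rt; Sephadex LH-20
Reagents that add atoms: none
Why: Catalytic hydrogenolysis cleaves the 21 benzyl ethers and both aryl C–Br bonds while the gallate esters, the interflavan bonds and all eight stereocentres are left alone.

## Compound list

1 | (+)-catechin, (2R,3S) | O[C@H]1Cc2c(O)cc(O)cc2O[C@@H]1c1ccc(O)c(O)c1 | starting material

2 | 5,7,3',4'-tetra-O-benzyl-(+)-catechin, (2R,3S) | O[C@H]1Cc2c(OCc9ccccc9)cc(OCc9ccccc9)cc2O[C@@H]1c8ccc(OCc9ccccc9)c(OCc9ccccc9)c8 | intermediate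

3 | 8-bromo-5,7,3',4'-tetra-O-benzyl-(+)-catechin, (2R,3S) | O[C@H]1Cc2c(OCc9ccccc9)cc(OCc9ccccc9)c(Br)c2O[C@@H]1c8ccc(OCc9ccccc9)c(OCc9ccccc9)c8 | intermediate

4 | (2R)-5,7-bis(benzyloxy)-2-[3,4-bis(benzyloxy)phenyl]-8-bromochroman-3-one | O=C1Cc2c(OCc9ccccc9)cc(OCc9ccccc9)c(Br)c2O[C@@H]1c8ccc(OCc9ccccc9)c(OCc9ccccc9)c8 | intermediate

5 | (2R)-3-(trimethylsilyloxy)-2H-chromene (C3=C4 silyl enol ether) of 4 | C[Si](C)(C)OC1=Cc2c(OCc9ccccc9)cc(OCc9ccccc9)c(Br)c2O[C@@H]1c8ccc(OCc9ccccc9)c(OCc9ccccc9)c8 | intermediate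

6 | O-bound phenyl(tosyloxy)iodanyl enolate of 4 (trivalent iodine, enolonium equivalent, 2R) | Cc7ccc(cc7)S(=O)(=O)OI(c7ccccc7)OC1=Cc2c(OCc9ccccc9)cc(OCc9ccccc9)c(Br)c2O[C@@H]1c8ccc(OCc9ccccc9)c(OCc9ccccc9)c8 | intermediate

7 | diketone dimer: unit T is the (2R)-flavan-3-one of 4 carrying at C4 (4β, trans to its 2-aryl) the C6 of unit M, a second (2R)-8-bromo-tetra-O-benzylflavan-3-one | O=C1[C@@H](c3c(OCc9ccccc9)c(Br)c4c(c3OCc9ccccc9)CC(=O)[C@@H](c8ccc(OCc9ccccc9)c(OCc9ccccc9)c8)O4)c2c(OCc9ccccc9)cc(OCc9ccccc9)c(Br)c2O[C@@H]1c8ccc(OCc9ccccc9)c(OCc9ccccc9)c8 | intermediate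

8 | 7 with the unit-M ketone as its C3=C4 trimethylsilyl enol ether | O=C1[C@@H](c3c(OCc9ccccc9)c(Br)c4c(c3OCc9ccccc9)C=C(O[Si](C)(C)C)[C@@H](c8ccc(OCc9ccccc9)c(OCc9ccccc9)c8)O4)c2c(OCc9ccccc9)cc(OCc9ccccc9)c(Br)c2O[C@@H]1c8ccc(OCc9ccccc9)c(OCc9ccccc9)c8 | intermediate

9 | (−)-epicatechin, (2R,3R) | O[C@@H]1Cc2c(O)cc(O)cc2O[C@@H]1c1ccc(O)c(O)c1 | starting material

10 | 5,7,3',4'-tetra-O-benzyl-(−)-epicatechin, (2R,3R) | O[C@@H]1Cc2c(OCc9ccccc9)cc(OCc9ccccc9)cc2O[C@@H]1c8ccc(OCc9ccccc9)c(OCc9ccccc9)c8 | intermediate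

11 | 3,4,5-tris(benzyloxy)benzoic acid | OC(=O)c1cc(OCc2ccccc2)c(OCc2ccccc2)c(OCc2ccccc2)c1 | starting material

12 | 5,7,3',4'-tetra-O-benzyl-(−)-epicatechin 3-O-(3,4,5-tri-O-benzylgallate), (2R,3R) | O=C(O[C@@H]1Cc2c(OCc9ccccc9)cc(OCc9ccccc9)cc2O[C@@H]1c8ccc(OCc9ccccc9)c(OCc9ccccc9)c8)c8cc(OCc9ccccc9)c(OCc9ccccc9)c(OCc9ccccc9)c8 | intermediate

13 | O-bound phenyl(tosyloxy)iodanyl enolate of the unit-M ketone of 7 (trivalent iodine) | O=C1[C@@H](c3c(OCc9ccccc9)c(Br)c4c(c3OCc9ccccc9)C=C(OI(c7ccccc7)OS(=O)(=O)c7ccc(C)cc7)[C@@H](c8ccc(OCc9ccccc9)c(OCc9ccccc9)c8)O4)c2c(OCc9ccccc9)cc(OCc9ccccc9)c(Br)c2O[C@@H]1c8ccc(OCc9ccccc9)c(OCc9ccccc9)c8 | intermediate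

14 | bis-ketone trimer: T (3-one, 4β) –(4→6)– M (3-one, 4β, 8-bromo) –(4→8)– B (unit of 12); both ketone units 2R and 2,4-trans | O=C1[C@@H](c3c(OCc9ccccc9)c(Br)c4c(c3OCc9ccccc9)[C@H](c5c(OCc9ccccc9)cc(OCc9ccccc9)c6c5O[C@H](c8ccc(OCc9ccccc9)c(OCc9ccccc9)c8)[C@H](OC(=O)c8cc(OCc9ccccc9)c(OCc9ccccc9)c(OCc9ccccc9)c8)C6)C(=O)[C@@H](c8ccc(OCc9ccccc9)c(OCc9ccccc9)c8)O4)c2c(OCc9ccccc9)cc(OCc9ccccc9)c(Br)c2O[C@@H]1c8ccc(OCc9ccccc9)c(OCc9ccccc9)c8 | intermediate

15 | diol trimer: as 14 with both ketones reduced to 3β-OH (units T and M 2,3-trans-3,4-cis) | O[C@H]1[C@@H](c3c(OCc9ccccc9)c(Br)c4c(c3OCc9ccccc9)[C@H](c5c(OCc9ccccc9)cc(OCc9ccccc9)c6c5O[C@H](c8ccc(OCc9ccccc9)c(OCc9ccccc9)c8)[C@H](OC(=O)c8cc(OCc9ccccc9)c(OCc9ccccc9)c(OCc9ccccc9)c8)C6)[C@H](O)[C@@H](c8ccc(OCc9ccccc9)c(OCc9ccccc9)c8)O4)c2c(OCc9ccccc9)cc(OCc9ccccc9)c(Br)c2O[C@@H]1c8ccc(OCc9ccccc9)c(OCc9ccccc9)c8 | intermediate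

16 | 8(T),8(M)-dibromo henicosa-O-benzyl ether of the target (three 3α-gallates; T and M 2,3-cis-3,4-trans) | O=C(O[C@@H]1[C@@H](c3c(OCc9ccccc9)c(Br)c4c(c3OCc9ccccc9)[C@H](c5c(OCc9ccccc9)cc(OCc9ccccc9)c6c5O[C@H](c8ccc(OCc9ccccc9)c(OCc9ccccc9)c8)[C@H](OC(=O)c8cc(OCc9ccccc9)c(OCc9ccccc9)c(OCc9ccccc9)c8)C6)[C@@H](OC(=O)c8cc(OCc9ccccc9)c(OCc9ccccc9)c(OCc9ccccc9)c8)[C@@H](c8ccc(OCc9ccccc9)c(OCc9ccccc9)c8)O4)c2c(OCc9ccccc9)cc(OCc9ccccc9)c(Br)c2O[C@@H]1c8ccc(OCc9ccccc9)c(OCc9ccccc9)c8)c8cc(OCc9ccccc9)c(OCc9ccccc9)c(OCc9ccccc9)c8 | intermediate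

17 | epicatechin 3-O-gallate-(4β→6)-epicatechin 3-O-gallate-(4β→8)-epicatechin 3-O-gallate (CNP0183218.1) | O=C(O[C@@H]1[C@@H](c2c(O)cc3c(c2O)[C@H](c2c(O)cc(O)c4c2O[C@H](c2ccc(O)c(O)c2)[C@H](OC(=O)c2cc(O)c(O)c(O)c2)C4)[C@@H](OC(=O)c2cc(O)c(O)c(O)c2)[C@@H](c2ccc(O)c(O)c2)O3)c2c(O)cc(O)cc2O[C@@H]1c1ccc(O)c(O)c1)c1cc(O)c(O)c(O)c1 | target

## Step count and risks

Total steps: 12. Longest linear sequence: 10 steps (steps 1 to 6 and 9 to 12, from (+)-catechin); steps 7 and 8 are the two-step branch to unit B.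

The three steps most likely to fail:

**Step 5 (the same chemistry recurs in step 9).** The enolonium is the keto tautomer of a 3-hydroxyflavylium ion, so loss of the C2 proton would aromatise it and erase C2. The trivalent-iodine reagent could also attack a benzyloxy-rich arene instead of the enol ether, and the facial bias at C4 rests on a remote 2-aryl group plus thermodynamic settling. The fallback sets out from 5 and comes back at 7. NBS (1.0 equiv, THF, −78 °C) brominates the enol ether carbon of 5 to give the 4,8-dibromo ketone F1. This is used cold and crude: AgOTf and 2,6-di-tert-butylpyridine in CH2Cl2 at −78 °C pull off the C4 bromide in the presence of 4 (3 equiv), so an isolable α-halo ketone with silver-assisted ionisation replaces the iodane and delivers 7.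

**Step 6.** The base may also deprotonate the more acidic but buried C4–H of unit T, or a C2–H, giving mixtures of enol ethers and eroding C2 or C4. The fallback sets out from 7 and comes back at 14, bypassing 8 and 13. Regitz diazo transfer (p-acetamidobenzenesulfonyl azide, DBU, MeCN, 0 °C) can only occur at a methylene, and only unit M has one next to a ketone. It gives the diazo ketone F2. Dirhodium tetraacetate Rh2(OAc)4 (2 mol %) in CH2Cl2 with 12 (3 equiv) then turns the diazo carbon into an electrophilic carbenoid that inserts into the C8–H of 12 (aromatic substitution), giving 14.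

**Step 11.** Two hindered secondary alcohols must invert. The equatorial leaving group lies anti to the C4–C4a bond and to O1, so aryl or oxygen participation (retention, ring contraction) and elimination to a flav-3-ene compete; Mitsunobu inversion of 2,3-trans flavan-3-ols is known to be capricious. The fallback sets out from 15 and comes back at 16. Tf2O/pyridine (CH2Cl2, −20 °C) gives the bis-triflate F3. Tetrabutylammonium nitrite in toluene/DMF at rt displaces both triflates with inversion to the bis-nitrite ester F4, which is hydrolysed on aqueous work-up to the 3α,3α-diol F5. Esterification of F5 with 11 (DCC, DMAP, CH2Cl2) proceeds with retention and gives 16. If step 10 delivers the 3α-alcohols instead of 15, that product is F5 itself and the same esterification leads to 16.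

Further compounds

F1 | step 5 | (2R)-4,8-dibromo-5,7,3',4'-tetra-O-benzylflavan-3-one (C4 epimer mixture) | O=C1C(Br)c2c(OCc9ccccc9)cc(OCc9ccccc9)c(Br)c2O[C@@H]1c8ccc(OCc9ccccc9)c(OCc9ccccc9)c8

F2 | step 6 | 7 with a diazo group at C4 of unit M (α-diazo ketone) | O=C1[C@@H](c3c(OCc9ccccc9)c(Br)c4c(c3OCc9ccccc9)C(=[N+]=[N-])C(=O)[C@@H](c8ccc(OCc9ccccc9)c(OCc9ccccc9)c8)O4)c2c(OCc9ccccc9)cc(OCc9ccccc9)c(Br)c2O[C@@H]1c8ccc(OCc9ccccc9)c(OCc9ccccc9)c8

F3 | step 11 | 3β,3β-bis(trifluoromethanesulfonate) of 15 | FC(F)(F)S(=O)(=O)O[C@H]1[C@@H](c3c(OCc9ccccc9)c(Br)c4c(c3OCc9ccccc9)[C@H](c5c(OCc9ccccc9)cc(OCc9ccccc9)c6c5O[C@H](c8ccc(OCc9ccccc9)c(OCc9ccccc9)c8)[C@H](OC(=O)c8cc(OCc9ccccc9)c(OCc9ccccc9)c(OCc9ccccc9)c8)C6)[C@H](OS(=O)(=O)C(F)(F)F)[C@@H](c8ccc(OCc9ccccc9)c(OCc9ccccc9)c8)O4)c2c(OCc9ccccc9)cc(OCc9ccccc9)c(Br)c2O[C@@H]1c8ccc(OCc9ccccc9)c(OCc9ccccc9)c8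

F4 | step 11 | 3α,3α-bis(nitrite ester), inverted at C3 of units T and M | O=NO[C@@H]1[C@@H](c3c(OCc9ccccc9)c(Br)c4c(c3OCc9ccccc9)[C@H](c5c(OCc9ccccc9)cc(OCc9ccccc9)c6c5O[C@H](c8ccc(OCc9ccccc9)c(OCc9ccccc9)c8)[C@H](OC(=O)c8cc(OCc9ccccc9)c(OCc9ccccc9)c(OCc9ccccc9)c8)C6)[C@@H](ON=O)[C@@H](c8ccc(OCc9ccccc9)c(OCc9ccccc9)c8)O4)c2c(OCc9ccccc9)cc(OCc9ccccc9)c(Br)c2O[C@@H]1c8ccc(OCc9ccccc9)c(OCc9ccccc9)c8

F5 | step 11 | 3α,3α-diol trimer (units T and M 2,3-cis-3,4-trans) | O[C@@H]1[C@@H](c3c(OCc9ccccc9)c(Br)c4c(c3OCc9ccccc9)[C@H](c5c(OCc9ccccc9)cc(OCc9ccccc9)c6c5O[C@H](c8ccc(OCc9ccccc9)c(OCc9ccccc9)c8)[C@H](OC(=O)c8cc(OCc9ccccc9)c(OCc9ccccc9)c(OCc9ccccc9)c8)C6)[C@@H](O)[C@@H](c8ccc(OCc9ccccc9)c(OCc9ccccc9)c8)O4)c2c(OCc9ccccc9)cc(OCc9ccccc9)c(Br)c2O[C@@H]1c8ccc(OCc9ccccc9)c(OCc9ccccc9)c8
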